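Remark on the chemistry: (S)-pent-1-yn-3-ol (25) is treated as a purchasable building block; it is otherwise obtained from the cheap racemate by lipase-catalysed acylation.

## Analysis of the target

The target is a 3-O-acylated eremophilane. Its core is a trans-fused decalin (ring A = C1–C5 and C10, ring B = C5–C10) with an ester oxygen on C3, methyl groups on C4 and C5, the ring-fusion hydrogen on C10, a hydroxyl on C9, a ketone on C8 and an isopropylidene group on C7. The bicycle carries five stereocentres, (3R,4R,5R,9S,10R). The C3 oxygen is α and equatorial, the C4 and C5 methyl groups are both β (C4 equatorial, C5 axial and quaternary), H-10 is α and trans to the C5 methyl, and the C9 hydroxyl is α, equatorial and cis to H-10. A sixth centre, (S)-C4′, lies in the acid part, (2Z)-4-[(2Z)-hex-2-enoyloxy]hex-2-enoic acid. Its two Z-enoates isomerise under base or nucleophilic catalysts, and its γ-oxygen would close to a butenolide if it were ever free next to the Z double bond. In the core the C8/C9 α-ketol can transpose or epimerise under base, and the cross-conjugated enone is a Michael acceptor. The difficulty is the contiguous C3–C4–C5–C10 array around the all-carbon quaternary C5, followed by three different oxidation levels on C7, C8 and C9. The route rests on the fact that C5 and C10 are the β- and α-carbons of a C9 carbonyl. A cyclohexenone that already holds the C5 methyl can therefore take up C4 (as a vinyl group) on C5 and C1–C3 (as an acrolein unit) on C10 in one operation, with ring B present from the start and ring A left to be closed between C3 and C4.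

## Retrosynthetic reasoning

**34 ⇒ 33 ⇒ 32.** The last operations only unmask. The C9 hydroxyl is kept as its 4-methoxybenzyl ether (33) so that C3 is the only acylation site, and both Z-enoates are carried as alkynes (32) so that no Z double bond is exposed to an acylation. Forward, the two ynoates must be semi-hydrogenated without touching the tetrasubstituted enone, and the benzyl-type ether must then be cleaved oxidatively under neutral conditions.

**32 ⇒ 24 + 31.** The C3–O ester bond is cut because this is the most convergent cut and leaves the side chain as one acid. Forward, the equatorial C3 hydroxyl of 24 is acylated by 31 while O9 is blocked.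

**31 ⇒ 30 ⇒ 28 + 29, and 28 ⇒ 27 ⇒ 25.** In the side chain the inner ester bond and the bond between the carboxyl carbon and the alkyne are cut. The C4′ centre is bought with 25, the carboxyl group comes from a carboxylation of its alkyne terminus, and a tert-butyl ester keeps the two acyl groups apart until acid 31 is released.

**24 ⇒ 23 ⇒ 21 ⇒ 18 + 19.** The C7=C11 double bond is cut as an aldol condensation because C7 is α to the C8 ketone and 19 brings C11–C13 in one piece. Forward, 18 must be enolised only towards C7, and the tertiary aldol must be dehydrated into conjugation.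

**18 ⇒ 17 ⇒ 15 ⇒ 14 ⇒ 12 ⇒ 11.** The C8 ketone and the C9 oxygen are traced back to the single C9 ketone of 11 through the C8–C9 alkene 14. Dihydroxylation from the face opposite to the axial C5 methyl sets the 9α-oxygen by substrate control. The equatorial and axial hydroxyls of 15 are then told apart, the first being etherified and the second oxidised.

**11 ⇒ 10 ⇒ 9 ⇒ 8.** Ring A is opened at C3–C4. This cut turns the C3 oxygen into an aldehyde oxygen and C4/C15 into a vinyl group on C5, so a ketyl–olefin radical cyclisation can close the ring and set C3 and C4 in one step. For this the C9 carbonyl must be masked as a ketal, which is removed afterwards.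

**8 ⇒ 7 ⇒ 6 ⇒ 5.** Aldehyde and ketone of 5 cannot be ketalised in the required sense directly, because the aldehyde is the more reactive carbonyl. It is therefore masked first as a dithioacetal (6), the ketone is then ketalised (7) and the aldehyde is released again (8). Compound 6 still has the free ketone and is the point at which the configuration at C10 is sorted out.

**5 ⇒ 1 + 2 + 3.** The bonds C4–C5 and C1–C10 are cut together. Forward, a copper-catalysed enantioselective conjugate addition of the vinyl group of 2 to 1 creates the quaternary C5 and delivers the regiodefined C9–C10 silyl enol ether 4, which is added to 3. Everything that is uncertain in the route is met in this first step.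

## Alternatives that were turned down

**Alternative 1:** Ring B is cut at C5–C6. Forward, the ring-A-bound silyloxytriene A1 would close thermally in a disrotatory 6π electrocyclisation to the 2-silyloxy-1,3-diene A2. In A1, C5=C10 lies in ring A, the central C8=C9 bond carries the silyloxy group on C8 with C10 and C7 cis, and C6=C7 is terminal.
- For it: ring B and the quaternary C5 arise in one reagent-free step, and C3 and C4 are already in place to steer the face on which C6 bonds. The oxygen also ends up on C8, where the target has its ketone. On this point the alternative is stronger than the chosen route, which has to move the oxygen from C9 to C8.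
- Against it: the cyclising terminus C5 is fully substituted and the central alkene is Z with a bulky silyloxy group, so the reactive conformer is strained. The closure needs heat, under which 1,5- and 1,7-hydrogen shifts compete. The C5 configuration depends only on torquoselectivity induced by the C4 methyl. After A2 the C9=C10 double bond still has to become H-10α and HO-9α, and C7 still has to be alkylidenated. A1 itself needs a multistep, geometry-defined synthesis.
- In comparison, the chosen route offers a key step on three purchasable compounds, with the quaternary centre set by a catalyst and ring B present from the start.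

**Alternative 2:** The whole skeleton is traced back to the acyclic diphosphate A3. Forward, an aristolochene synthase ionises A3, closes a ten-membered ring and then the transannular C5–C10 bond, and a hydride shift followed by a methyl shift places the methyl on C5, which gives (+)-aristolochene A4.
- For it: both rings, the 4β,5β-dimethyl pair (same configuration as in the target) and the C7 side-chain carbon come from an achiral precursor in one enzymatic step. In skeleton construction and step economy the alternative is clearly stronger.
- Against it: A4 is a hydrocarbon. The C3 oxygen of the target lies on an unactivated methylene far from both double bonds and could only come from a second, selective C–H oxidation enzyme. The C8/C9 oxygens must be developed from the C9=C10 alkene with control of C10, and the isopropenyl double bond must be moved into conjugation. The approach also needs enzyme expression and a supply of A3.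
- In comparison, the chosen route offers oxygen atoms on C3 and C9 that arrive with the building blocks (the aldehyde of 3 and the ketone of 1) and a purely chemical sequence.

**Alternative 3:** The ring-fusion bond C5–C10 is cut, which leads to the ten-membered enedione A5. Forward, a chiral primary amine condenses with the C9 ketone, the C10 enamine adds across the ring to C5 of the enone, and protonation at C4 gives the dione A6.
- For it: one step closes both rings and sets C5, C10 and C4, with oxygen exactly on C3 and C9 and with the trans ring fusion fixed in the same event. In convergence of stereocentres and in control of C10 the alternative is stronger than the chosen route, which must deal with C10 separately.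
- Against it: A5 is a medium ring with a tetrasubstituted enone and is costly to make. The acceptor carbon is β,β-disubstituted, and enamine additions that create quaternary centres at such carbons are slow. The catalyst must distinguish the C9 ketone from the enone carbonyl and impose one ring conformation for three centres. C4 is set by a protonation and not by the catalyst.
- In comparison, the chosen route offers precursors that are bought, a first step that tests the main risk at once, and a ring B that never has to be cyclised.

Key step: step 1

## Route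

Step 1
Reactants: 1 3-methylcyclohex-2-en-1-one; 2 vinylmagnesium bromide; 3 acrolein
Product: 5 (2R,3R)-3-methyl-2-(3-oxopropyl)-3-vinylcyclohexan-1-one, via silyl enol ether 4 (not isolated)
Conditions: CuBr·SMe2 (5 mol%), N,N-bis(1-phenylethyl)-1,1′-binaphthyl-2,2′-diyl phosphoramidite (10 mol%; the antipode that gives (R)-4), Me3SiCl, slow addition of 2, THF, −78 °C; Et3N, pentane, filtration (crude 4); then 3, (5S)-5-benzyl-2,2,3-trimethylimidazolidin-4-one hydrochloride (20 mol%), t-BuOH/i-PrOH, 0 °C; H2O
Reagents that add atoms: chlorotrimethylsilane, C[Si](C)(C)Cl (silyl group of intermediate 4 only)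
Why: Transmetallation of 2 to the phosphoramidite–copper complex gives a vinylcopper species that binds the enone 1 and, assisted by Me3SiCl, transfers vinyl to C5, so that the C4–C5 bond and the quaternary centre arise together and the enolate is silylated on oxygen as the regiodefined C9–C10 enol ether 4. The closest known reactions are copper-catalysed enantioselective additions of alkyl Grignard reagents and of alkenylaluminium reagents to this very enone; ligand-controlled transfer of an unsubstituted vinyl group from magnesium is the untested element, which is why this step carries the risk of the route. The configuration at C5 is set by the ligand, whose antipode is chosen to give (R)-4. In the second stage the secondary amine condenses with 3 to an iminium ion that is attacked only at its β-carbon, so 4 adds through C10 in a Mukaiyama–Michael reaction (C1–C10 bond) and hydrolysis releases the aldehyde; a strong Lewis acid such as TiCl4 is avoided because enals then react at the carbonyl carbon. No ring is closed. C10 is formed under kinetic control by attack anti to the pseudoaxial substituent on C5 in the half-chair of 4; a modest preference for the trans isomer 5 is expected because the flat vinyl group tolerates the pseudoaxial site better than methyl, but equilibration cannot improve it, since the two epimers differ only in which of these two groups is axial, so both epimers are carried into step 2 and separated there. The selectivities needed are 1,4 over 1,2 in both stages, secured by the silyl-assisted copper pathway and by iminium activation, and regiocontrol of the enolate, which the conjugate addition itself provides.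

Step 2
Reactants: 5 (2R,3R)-3-methyl-2-(3-oxopropyl)-3-vinylcyclohexan-1-one
Product: 6 (2R,3R)-2-[2-(1,3-dithian-2-yl)ethyl]-3-methyl-3-vinylcyclohexan-1-one
Conditions: propane-1,3-dithiol, BF3·OEt2 (cat.), CH2Cl2, −40 → −10 °C; chromatography
Reagents that add atoms: propane-1,3-dithiol, SCCCS
Why: Lewis-acid-catalysed dithioacetalisation is much faster at the unhindered aldehyde than at the ketone, which is flanked by the branched C10 and the quaternary C5, so only C3 is masked. The ketone stays free, so the C10 epimers are separated at this stage and the unwanted one remains epimerisable for recycling (see the risk notes).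

Step 3
Reactants: 6 (2R,3R)-2-[2-(1,3-dithian-2-yl)ethyl]-3-methyl-3-vinylcyclohexan-1-one
Product: 7 2-{2-[(6R,7R)-7-methyl-7-vinyl-1,4-dioxaspiro[4.5]decan-6-yl]ethyl}-1,3-dithiane
Conditions: Me3SiOCH2CH2OSiMe3, Me3SiOTf (5 mol%), CH2Cl2, −78 → −20 °C
Reagents that add atoms: 1,2-bis(trimethylsilyloxy)ethane, C[Si](C)(C)OCCO[Si](C)(C)C
Why: Silyl-triflate-catalysed ketalisation with the bis-silyl ether of ethylene glycol works on hindered ketones at low temperature under aprotic conditions, so C10 is not epimerised and the dithiane is untouched. The dioxolane makes C9 inert to the one-electron reductant of step 5.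

Step 4
Reactants: 7 2-{2-[(6R,7R)-7-methyl-7-vinyl-1,4-dioxaspiro[4.5]decan-6-yl]ethyl}-1,3-dithiane
Product: 8 3-[(6R,7R)-7-methyl-7-vinyl-1,4-dioxaspiro[4.5]decan-6-yl]propanal
Conditions: MeI, CaCO3, MeCN/H2O, 45 °C
Reagents that add atoms: water, O
Why: S-Methylation turns the dithiane sulfur into a leaving group and buffered hydrolysis releases the aldehyde; the dioxolane survives because CaCO3 takes up the HI, and the vinyl group does not react with MeI.

Step 5
Reactants: 8 3-[(6R,7R)-7-methyl-7-vinyl-1,4-dioxaspiro[4.5]decan-6-yl]propanal
Product: 9 9,9-ethylenedioxy-11,12,13-trinoreremophilan-3α-ol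
Conditions: SmI2 (3 equiv), HMPA, t-BuOH, THF, 0 °C → rt, slow addition of 8
Reagents that add atoms: none
Why: SmI2–HMPA reduces the aldehyde to a ketyl radical that adds 6-exo-trig to the internal vinyl carbon C4 (ketyl–olefin cyclisation); the primary C15 radical is reduced further and protonated by t-BuOH to the methyl group. In the chair-like transition state built on the trans-diequatorial arms of ring B, the samarium-bound oxygen avoids the axial site on C3, which is 1,3-diaxial to the C5 methyl, and the alkene terminus lies equatorial, so the 3α-hydroxyl and the 4β-methyl (both equatorial, trans to each other) should result.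

Step 6
Reactants: 9 9,9-ethylenedioxy-11,12,13-trinoreremophilan-3α-ol
Product: 10 3α-(tert-butyldimethylsilyloxy)-9,9-ethylenedioxy-11,12,13-trinoreremophilane
Conditions: TBSCl, imidazole, DMF, 40 °C
Reagents that add atoms: tert-butyldimethylsilyl chloride, CC(C)(C)[Si](C)(C)Cl
Why: Standard silylation of an equatorial secondary alcohol; the silyl ether is chosen because it survives butyllithium, OsO4, LDA and mesylation and is later cleaved by fluoride in the presence of the 4-methoxybenzyl ether.

Step 7
Reactants: 10 3α-(tert-butyldimethylsilyloxy)-9,9-ethylenedioxy-11,12,13-trinoreremophilane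
Product: 11 3α-(tert-butyldimethylsilyloxy)-11,12,13-trinoreremophilan-9-one
Conditions: PPTS, acetone/H2O, 50 °C
Reagents that add atoms: water, O
Why: Mild acid-catalysed ketal cleavage frees the C9 ketone without cleaving the secondary silyl ether; the weak acid and short contact time limit enolisation towards C10.

Step 8
Reactants: 11 3α-(tert-butyldimethylsilyloxy)-11,12,13-trinoreremophilan-9-one
Product: 12 3α-(tert-butyldimethylsilyloxy)-11,12,13-trinoreremophilan-9-one 2,4,6-triisopropylbenzenesulfonylhydrazone
Conditions: 2,4,6-triisopropylbenzenesulfonohydrazide, THF, rt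
Reagents that add atoms: 2,4,6-triisopropylbenzenesulfonohydrazide, CC(C)c1cc(C(C)C)c(S(=O)(=O)NN)c(C(C)C)c1
Why: Condensation of the ketone with the arylsulfonyl hydrazide; the triisopropylphenyl derivative is used because its hydrazones form without added acid and break down to the vinyl anion at low temperature.

Step 9
Reactants: 12 3α-(tert-butyldimethylsilyloxy)-11,12,13-trinoreremophilan-9-one 2,4,6-triisopropylbenzenesulfonylhydrazone
Product: 14 3α-(tert-butyldimethylsilyloxy)-11,12,13-trinoreremophil-8-ene, via vinyllithium 13 (not isolated)
Conditions: n-BuLi (2.2 equiv), THF, −78 → 0 °C; H2O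
Reagents that add atoms: n-butyllithium, [Li]CCCC (lithium of intermediate 13 only)
Why: Shapiro reaction: the second equivalent of base removes a proton from C8, the less substituted α-carbon, and loss of sulfinate and N2 gives the C9 vinyllithium 13, which is protonated to the C8–C9 alkene. C10 is not touched, so the trans ring fusion is kept.

Step 10
Reactants: 14 3α-(tert-butyldimethylsilyloxy)-11,12,13-trinoreremophil-8-ene
Product: 15 3α-(tert-butyldimethylsilyloxy)-11,12,13-trinoreremophilane-8α,9α-diol
Conditions: OsO4 (2 mol%), NMO, acetone/H2O, rt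
Reagents that add atoms: osmium tetroxide, O=[Os](=O)(=O)=O; N-methylmorpholine N-oxide, C[N+]1([O-])CCOCC1; water, O
Why: Catalytic cis-dihydroxylation; OsO4 approaches the C8–C9 alkene from the α face because the axial C5 methyl, in a 1,3-relation to C9, shields the β face. This gives the 8α,9α-diol with the C9 hydroxyl equatorial and the C8 hydroxyl axial.

Step 11
Reactants: 15 3α-(tert-butyldimethylsilyloxy)-11,12,13-trinoreremophilane-8α,9α-diol
Product: 17 3α-(tert-butyldimethylsilyloxy)-9α-(4-methoxybenzyloxy)-11,12,13-trinoreremophilan-8α-ol, via stannylene acetal 16 (not isolated)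
Conditions: Bu2SnO, toluene, reflux (−H2O); then 4-methoxybenzyl chloride, Bu4NI, 70 °C
Reagents that add atoms: dibutyltin oxide, CCCC[Sn](=O)CCCC (tin of intermediate 16 only); 4-methoxybenzyl chloride, COc1ccc(CCl)cc1
Why: A cis-diol forms a five-membered dibutylstannylene acetal in which the equatorial oxygen is the more nucleophilic one, so halide-promoted benzylation should go to O9 and leave the axial C8 hydroxyl free (regioselective alkylation through a tin acetal).

Step 12
Reactants: 17 3α-(tert-butyldimethylsilyloxy)-9α-(4-methoxybenzyloxy)-11,12,13-trinoreremophilan-8α-ol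
Product: 18 3α-(tert-butyldimethylsilyloxy)-9α-(4-methoxybenzyloxy)-11,12,13-trinoreremophilan-8-one
Conditions: Dess–Martin periodinane, NaHCO3, CH2Cl2, rt
Reagents that add atoms: none
Why: Dess–Martin oxidation of the remaining axial secondary alcohol under buffered conditions. C9 should not epimerise, and its equatorial ether is in any case the more stable arrangement because the axial site is 1,3-diaxial to the C5 methyl.

Step 13
Reactants: 18 3α-(tert-butyldimethylsilyloxy)-9α-(4-methoxybenzyloxy)-11,12,13-trinoreremophilan-8-one; 19 acetone
Product: 21 3α-(tert-butyldimethylsilyloxy)-11-hydroxy-9α-(4-methoxybenzyloxy)eremophilan-8-one, via lithium enolate 20 (not isolated)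
Conditions: LDA, THF, −78 °C; 19 (excess), −78 °C; AcOH, −78 °C
Reagents that add atoms: lithium diisopropylamide, [Li+].CC(C)[N-]C(C)C (lithium of intermediate 20 only)
Why: Kinetic deprotonation of the α-alkoxy ketone by LDA occurs at the unhindered C7 methylene and not at the oxygen-bearing C9; the enolate 20 adds to 19 in an aldol reaction, and the cold quench prevents retro-aldol cleavage. The C7 configuration (side chain expected equatorial) is lost in step 14.

Step 14
Reactants: 21 3α-(tert-butyldimethylsilyloxy)-11-hydroxy-9α-(4-methoxybenzyloxy)eremophilan-8-one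
Product: 23 3α-(tert-butyldimethylsilyloxy)-9α-(4-methoxybenzyloxy)eremophil-7(11)-en-8-one, via tertiary mesylate 22 (not isolated)
Conditions: MsCl, Et3N, CH2Cl2, −10 °C; then DBU, 0 °C → rt
Reagents that add atoms: methanesulfonyl chloride, CS(=O)(=O)Cl (mesyl group of intermediate 22 only)
Why: Sulfene-type mesylation reaches the tertiary alcohol, and base-induced E1cB elimination through the C7 enolate gives the tetrasubstituted conjugated C7=C11 alkene and not the deconjugated isopropenyl isomer.

Step 15
Reactants: 23 3α-(tert-butyldimethylsilyloxy)-9α-(4-methoxybenzyloxy)eremophil-7(11)-en-8-one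
Product: 24 3α-hydroxy-9α-(4-methoxybenzyloxy)eremophil-7(11)-en-8-one
Conditions: HF·pyridine, pyridine/THF, 0 °C → rt
Reagents that add atoms: none
Why: Fluoride cleaves the silyl ether; the buffered reagent leaves the 4-methoxybenzyl ether, the enone and the C9 centre alone.

Step 16
Reactants: 25 (S)-pent-1-yn-3-ol
Product: 27 (4S)-4-hydroxyhex-2-ynoic acid, via dilithio derivative 26 (not isolated)
Conditions: n-BuLi (2.1 equiv), THF, −78 °C; CO2, −78 → 0 °C; aq. HCl
Reagents that add atoms: n-butyllithium, [Li]CCCC (lithium of intermediate 26 only); carbon dioxide, O=C=O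
Why: Double deprotonation gives the alkoxide acetylide 26, whose carbon end adds to CO2 (carboxylation of a terminal alkyne); the stereocentre is not involved.

Step 17
Reactants: 27 (4S)-4-hydroxyhex-2-ynoic acid
Product: 28 tert-butyl (4S)-4-hydroxyhex-2-ynoate
Conditions: tert-butyl 2,2,2-trichloroacetimidate, CH2Cl2/cyclohexane, rt
Reagents that add atoms: tert-butyl 2,2,2-trichloroacetimidate, CC(C)(C)OC(=N)C(Cl)(Cl)Cl
Why: The carboxylic acid protonates the imidate and is tert-butylated without added acid, whereas the propargylic alcohol is not; this gives an acid-labile ester orthogonal to the inner ester formed next.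

Step 18
Reactants: 28 tert-butyl (4S)-4-hydroxyhex-2-ynoate; 29 hex-2-ynoic acid
Product: 30 tert-butyl (4S)-4-(hex-2-ynoyloxy)hex-2-ynoate
Conditions: DCC, DMAP (5 mol%), CH2Cl2, 0 °C
Reagents that add atoms: none
Why: Carbodiimide esterification (Steglich type) of the secondary propargylic alcohol; as alkynes, neither acyl unit has a double-bond geometry to lose.

Step 19
Reactants: 30 tert-butyl (4S)-4-(hex-2-ynoyloxy)hex-2-ynoate
Product: 31 (4S)-4-(hex-2-ynoyloxy)hex-2-ynoic acid
Conditions: CF3CO2H, CH2Cl2, 0 °C → rt
Reagents that add atoms: none
Why: Acidolysis of the tert-butyl ester with loss of isobutene; the propargylic ester and the ynoates are stable to CF3CO2H.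

Step 20
Reactants: 24 3α-hydroxy-9α-(4-methoxybenzyloxy)eremophil-7(11)-en-8-one; 31 (4S)-4-(hex-2-ynoyloxy)hex-2-ynoic acid
Product: 32 9α-(4-methoxybenzyloxy)-8-oxoeremophil-7(11)-en-3α-yl (4S)-4-(hex-2-ynoyloxy)hex-2-ynoate
Conditions: DCC, DMAP (0.1 equiv), CH2Cl2, −20 → 0 °C
Reagents that add atoms: none
Why: Carbodiimide esterification of the equatorial C3 hydroxyl, the only free hydroxyl of 24; low temperature and little DMAP are used to limit base-induced isomerisation of the 4-acyloxy-ynoate to an allene.

Step 21
Reactants: 32 9α-(4-methoxybenzyloxy)-8-oxoeremophil-7(11)-en-3α-yl (4S)-4-(hex-2-ynoyloxy)hex-2-ynoate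
Product: 33 9α-(4-methoxybenzyloxy)-8-oxoeremophil-7(11)-en-3α-yl (2Z,4S)-4-[(2Z)-hex-2-enoyloxy]hex-2-enoate
Conditions: H2 (1 atm), Pd/CaCO3 poisoned with Pb(OAc)2 (Lindlar catalyst), quinoline, EtOAc, rt
Reagents that add atoms: none
Why: Semi-hydrogenation on the lead-poisoned palladium catalyst adds H2 syn to each ynoate and gives both Z-enoates; the tetrasubstituted enone alkene and the benzyl-type ether should not be reduced under these conditions.

Step 22
Reactants: 33 9α-(4-methoxybenzyloxy)-8-oxoeremophil-7(11)-en-3α-yl (2Z,4S)-4-[(2Z)-hex-2-enoyloxy]hex-2-enoate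
Product: 34 9α-hydroxy-8-oxoeremophil-7(11)-en-3α-yl (2Z,4S)-4-[(2Z)-hex-2-enoyloxy]hex-2-enoate
Conditions: DDQ, CH2Cl2/pH 7 buffer, 0 °C → rt
Reagents that add atoms: none
Why: DDQ oxidises the electron-rich benzyl ether to an oxocarbenium ion that water cleaves, freeing the C9 hydroxyl under neutral conditions that spare the Z-enoates, the esters and the α-ketol.

## Compound list

1 | 3-methylcyclohex-2-en-1-one | CC1=CC(=O)CCC1 | starting material
2 | vinylmagnesium bromide | C=C[Mg]Br | starting material
3 | acrolein | C=CC=O | starting material
4 | (R)-trimethyl[(3-methyl-3-vinylcyclohex-1-en-1-yl)oxy]silane | C[Si](C)(C)OC1=C[C@@](C)(C=C)CCC1 | intermediate (not isolated)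
5 | (2R,3R)-3-methyl-2-(3-oxopropyl)-3-vinylcyclohexan-1-one (chain trans to vinyl) | O=CCC[C@H]1C(=O)CCC[C@]1(C)C=C | intermediate
6 | (2R,3R)-2-[2-(1,3-dithian-2-yl)ethyl]-3-methyl-3-vinylcyclohexan-1-one | C1(SCCCS1)CC[C@H]2C(=O)CCC[C@]2(C)C=C | intermediate
7 | 2-{2-[(6R,7R)-7-methyl-7-vinyl-1,4-dioxaspiro[4.5]decan-6-yl]ethyl}-1,3-dithiane | C1(SCCCS1)CC[C@H]2C3(OCCO3)CCC[C@]2(C)C=C | intermediate
8 | 3-[(6R,7R)-7-methyl-7-vinyl-1,4-dioxaspiro[4.5]decan-6-yl]propanal | O=CCC[C@H]1C2(OCCO2)CCC[C@]1(C)C=C | intermediate
9 | 9,9-ethylenedioxy-11,12,13-trinoreremophilan-3α-ol (3R,4R,5R,10R; 4β,5β-dimethyl, H-10α) | O[C@@H]1CC[C@H]2C3(OCCO3)CCC[C@]2(C)[C@H]1C | intermediate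
10 | 3α-(tert-butyldimethylsilyloxy)-9,9-ethylenedioxy-11,12,13-trinoreremophilane | CC(C)(C)[Si](C)(C)O[C@@H]1CC[C@H]2C3(OCCO3)CCC[C@]2(C)[C@H]1C | intermediate
11 | 3α-(tert-butyldimethylsilyloxy)-11,12,13-trinoreremophilan-9-one | CC(C)(C)[Si](C)(C)O[C@@H]1CC[C@H]2C(=O)CCC[C@]2(C)[C@H]1C | intermediate
12 | 2,4,6-triisopropylbenzenesulfonylhydrazone of 11 | CC(C)(C)[Si](C)(C)O[C@@H]1CC[C@H]2C(=NNS(=O)(=O)c3c(C(C)C)cc(C(C)C)cc3C(C)C)CCC[C@]2(C)[C@H]1C | intermediate
13 | 9-lithio-3α-(tert-butyldimethylsilyloxy)-11,12,13-trinoreremophil-8-ene | CC(C)(C)[Si](C)(C)O[C@@H]1CC[C@H]2C([Li])=CCC[C@]2(C)[C@H]1C | intermediate (not isolated)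
14 | 3α-(tert-butyldimethylsilyloxy)-11,12,13-trinoreremophil-8-ene | CC(C)(C)[Si](C)(C)O[C@@H]1CC[C@H]2C=CCC[C@]2(C)[C@H]1C | intermediate
15 | 3α-(tert-butyldimethylsilyloxy)-11,12,13-trinoreremophilane-8α,9α-diol | CC(C)(C)[Si](C)(C)O[C@@H]1CC[C@H]2[C@H](O)[C@H](O)CC[C@]2(C)[C@H]1C | intermediate
16 | 8α,9α-O-dibutylstannylene acetal of 15 | CC(C)(C)[Si](C)(C)O[C@@H]1CC[C@H]2[C@@H]3O[Sn](CCCC)(CCCC)O[C@@H]3CC[C@]2(C)[C@H]1C | intermediate (not isolated)
17 | 3α-(tert-butyldimethylsilyloxy)-9α-(4-methoxybenzyloxy)-11,12,13-trinoreremophilan-8α-ol | CC(C)(C)[Si](C)(C)O[C@@H]1CC[C@H]2[C@H](OCc3ccc(OC)cc3)[C@H](O)CC[C@]2(C)[C@H]1C | intermediate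
18 | 3α-(tert-butyldimethylsilyloxy)-9α-(4-methoxybenzyloxy)-11,12,13-trinoreremophilan-8-one | CC(C)(C)[Si](C)(C)O[C@@H]1CC[C@H]2[C@H](OCc3ccc(OC)cc3)C(=O)CC[C@]2(C)[C@H]1C | intermediate
19 | acetone | CC(C)=O | starting material
20 | lithium C7–C8 enolate of 18 | CC(C)(C)[Si](C)(C)O[C@@H]1CC[C@H]2[C@H](OCc3ccc(OC)cc3)C(O[Li])=CC[C@]2(C)[C@H]1C | intermediate (not isolated)
21 | 3α-(tert-butyldimethylsilyloxy)-11-hydroxy-9α-(4-methoxybenzyloxy)eremophilan-8-one (side chain 7α expected) | CC(C)(C)[Si](C)(C)O[C@@H]1CC[C@H]2[C@H](OCc3ccc(OC)cc3)C(=O)[C@H](C(C)(C)O)C[C@]2(C)[C@H]1C | intermediate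
22 | 11-methanesulfonate of 21 | CC(C)(C)[Si](C)(C)O[C@@H]1CC[C@H]2[C@H](OCc3ccc(OC)cc3)C(=O)[C@H](C(C)(C)OS(C)(=O)=O)C[C@]2(C)[C@H]1C | intermediate (not isolated)
23 | 3α-(tert-butyldimethylsilyloxy)-9α-(4-methoxybenzyloxy)eremophil-7(11)-en-8-one | CC(C)(C)[Si](C)(C)O[C@@H]1CC[C@H]2[C@H](OCc3ccc(OC)cc3)C(=O)C(=C(C)C)C[C@]2(C)[C@H]1C | intermediate
24 | 3α-hydroxy-9α-(4-methoxybenzyloxy)eremophil-7(11)-en-8-one | O[C@@H]1CC[C@H]2[C@H](OCc3ccc(OC)cc3)C(=O)C(=C(C)C)C[C@]2(C)[C@H]1C | intermediate
25 | (S)-pent-1-yn-3-ol | CC[C@H](O)C#C | starting material
26 | dilithium alkoxide acetylide of 25 | CC[C@H](O[Li])C#C[Li] | intermediate (not isolated)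
27 | (4S)-4-hydroxyhex-2-ynoic acid | CC[C@H](O)C#CC(=O)O | intermediate
28 | tert-butyl (4S)-4-hydroxyhex-2-ynoate | CC[C@H](O)C#CC(=O)OC(C)(C)C | intermediate
29 | hex-2-ynoic acid | CCCC#CC(=O)O | starting material
30 | tert-butyl (4S)-4-(hex-2-ynoyloxy)hex-2-ynoate | CCCC#CC(=O)O[C@@H](CC)C#CC(=O)OC(C)(C)C | intermediate
31 | (4S)-4-(hex-2-ynoyloxy)hex-2-ynoic acid | CCCC#CC(=O)O[C@@H](CC)C#CC(=O)O | intermediate
32 | 9α-(4-methoxybenzyloxy)-8-oxoeremophil-7(11)-en-3α-yl (4S)-4-(hex-2-ynoyloxy)hex-2-ynoate | CCCC#CC(=O)O[C@@H](CC)C#CC(=O)O[C@@H]1CC[C@H]2[C@H](OCc3ccc(OC)cc3)C(=O)C(=C(C)C)C[C@]2(C)[C@H]1C | intermediate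
33 | 9α-(4-methoxybenzyloxy)-8-oxoeremophil-7(11)-en-3α-yl (2Z,4S)-4-[(2Z)-hex-2-enoyloxy]hex-2-enoate | CCC/C=C\C(=O)O[C@H](/C=C\C(=O)O[C@@H]1CC[C@H]2[C@H](OCc3ccc(OC)cc3)C(=O)C(=C(C)C)C[C@]2(C)[C@H]1C)CC | intermediate
34 | (3R,4R,5R,9S,10R)-9-hydroxy-8-oxoeremophil-7(11)-en-3-yl (2Z,4S)-4-[(2Z)-hex-2-enoyloxy]hex-2-enoate (CNP0170141.1) | CCC/C=C\C(=O)O[C@H](/C=C\C(=O)O[C@@H]1CC[C@H]2[C@H](O)C(=O)C(=C(C)C)C[C@]2(C)[C@H]1C)CC | target

## Step count and risk

Total step count: 22 (15 on the core, 4 on the side-chain acid, 3 after the union). Longest linear sequence: 18 steps (steps 1–15 and 20–22).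

Steps least certain to work:

**Step 1 (key step).** The most likely failure is poor facial selectivity in the vinyl transfer to C5. Ligand-controlled copper catalysis is established on this enone for alkyl Grignard reagents and for alkenylaluminium reagents, but not for an unsubstituted vinyl Grignard reagent, which may also add in part to the carbonyl group. A second weakness is premature loss of the silyl group of 4 under the protic conditions of the Michael stage.
Fallback: it sets out from 1 and returns at 5. The vinyl group is introduced with the known copper–carbene-catalysed enantioselective addition of diisobutyl[1-(trimethylsilyl)vinyl]aluminium (from ethynyltrimethylsilane and i-Bu2AlH; CuCl2·2H2O with a chiral sulfonate-bearing imidazolinium salt as carbene precursor). The aluminium enolate is silylated with Me3SiOTf to trimethyl({(3S)-3-methyl-3-[1-(trimethylsilyl)vinyl]cyclohex-1-en-1-yl}oxy)silane F1. F1 is added to 3 as in step 1 to give (2R,3S)-3-methyl-2-(3-oxopropyl)-3-[1-(trimethylsilyl)vinyl]cyclohexan-1-one F2. Protodesilylation of the vinylsilane with CF3CO2H at 0 °C then gives 5.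

**Step 2 (sorting of C10).** Step 1 may deliver the two C10 epimers in nearly equal amounts, because neither kinetic nor thermodynamic control distinguishes methyl from vinyl strongly, and the separation may cost material.
Fallback: it sets out from 5 and returns at 6. After thioacetalisation the unwanted epimer (2S,3R)-2-[2-(1,3-dithian-2-yl)ethyl]-3-methyl-3-vinylcyclohexan-1-one F3 is not discarded. It is equilibrated through its C9–C10 enolate with NaOMe in MeOH, which is safe here because the aldehyde is masked and no aldol partner is present. The mixture is separated again, so F3 is converted batch by batch into 6 by recycling and not by selectivity.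

**Step 5 (ring A closure).** A 6-exo ketyl addition to an unactivated vinyl group is slow, so simple reduction of the aldehyde to the primary alcohol and pinacol coupling can outrun cyclisation. The face of C4 is also controlled only by the chair preference.
Fallback: it sets out from 5 (trans epimer) and returns at 11. The polarity is reversed: an iron-hydride hydrogen-atom transfer (Fe(acac)3, PhSiH3, EtOH, 60 °C) places a hydrogen on C15 and a radical on C4, which adds 6-exo to the aldehyde carbon. The C9 ketone is out of reach, so no protection is needed. This gives 3α-hydroxy-11,12,13-trinoreremophilan-9-one F4, which is silylated (TBSCl, imidazole) to 11. This also bypasses steps 2–4 and 7.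

**Steps 8–9 (Shapiro olefination).** With the C9 ketone free, C10 can epimerise through the enol or the ene-hydrazine during hydrazone formation, and the hindered ketone may condense slowly.
Fallback: it sets out from 11 and returns at 14. Kinetic deprotonation at C8 with KHMDS and trapping with PhNTf2 at −78 °C gives the enol triflate 3α-(tert-butyldimethylsilyloxy)-11,12,13-trinoreremophil-8-en-9-yl trifluoromethanesulfonate F5. F5 is reduced to 14 with Pd(OAc)2, PPh3, Bu3N and HCO2H in DMF.

**Step 11 (differentiation of the diol).** The equatorial O9 lies next to the ring fusion, so benzylation of the tin acetal may be slow or may go in part to O8.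
Fallback: it sets out from 15 and returns at 18. The order is inverted: the tin acetal is oxidised with Br2 (brominolysis, expected to oxidise the axial C8 carbinol) to 3α-(tert-butyldimethylsilyloxy)-9α-hydroxy-11,12,13-trinoreremophilan-8-one F6. The ketol hydroxyl is then etherified with 4-methoxybenzyl trichloroacetimidate and La(OTf)3 to give 18.

**Steps 20–21 (union and alkyne reduction).** The activated 4-acyloxy-ynoic acid may isomerise to an allene under DMAP, and the late double semi-hydrogenation may over-reduce.
Fallback: it sets out from 30 and returns at 33. The Z geometry is set before the union: 30 is semi-hydrogenated over the same poisoned palladium catalyst to tert-butyl (2Z,4S)-4-[(2Z)-hex-2-enoyloxy]hex-2-enoate F7. F7 is cleaved with CF3CO2H to (2Z,4S)-4-[(2Z)-hex-2-enoyloxy]hex-2-enoic acid F8. F8 is coupled with 24 through its 2,4,6-trichlorobenzoyl mixed anhydride (Yamaguchi esterification with the minimum of DMAP) to give 33.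

## Further compounds

F1 | step 1 | trimethyl({(3S)-3-methyl-3-[1-(trimethylsilyl)vinyl]cyclohex-1-en-1-yl}oxy)silane | C[Si](C)(C)OC1=C[C@@](C)(C(=C)[Si](C)(C)C)CCC1
F2 | step 1 | (2R,3S)-3-methyl-2-(3-oxopropyl)-3-[1-(trimethylsilyl)vinyl]cyclohexan-1-one | O=CCC[C@H]1C(=O)CCC[C@]1(C)C(=C)[Si](C)(C)C
F3 | step 2 | (2S,3R)-2-[2-(1,3-dithian-2-yl)ethyl]-3-methyl-3-vinylcyclohexan-1-one | C1(SCCCS1)CC[C@@H]2C(=O)CCC[C@]2(C)C=C
F4 | step 5 | 3α-hydroxy-11,12,13-trinoreremophilan-9-one | O[C@@H]1CC[C@H]2C(=O)CCC[C@]2(C)[C@H]1C
F5 | step 9 | 3α-(tert-butyldimethylsilyloxy)-11,12,13-trinoreremophil-8-en-9-yl trifluoromethanesulfonate | CC(C)(C)[Si](C)(C)O[C@@H]1CC[C@H]2C(OS(=O)(=O)C(F)(F)F)=CCC[C@]2(C)[C@H]1C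
F6 | step 11 | 3α-(tert-butyldimethylsilyloxy)-9α-hydroxy-11,12,13-trinoreremophilan-8-one | CC(C)(C)[Si](C)(C)O[C@@H]1CC[C@H]2[C@H](O)C(=O)CC[C@]2(C)[C@H]1C
F7 | step 20 | tert-butyl (2Z,4S)-4-[(2Z)-hex-2-enoyloxy]hex-2-enoate | CCC/C=C\C(=O)O[C@H](/C=C\C(=O)OC(C)(C)C)CC
F8 | step 20 | (2Z,4S)-4-[(2Z)-hex-2-enoyloxy]hex-2-enoic acid | CCC/C=C\C(=O)O[C@H](/C=C\C(=O)O)CC
A1 | alternative 1 | 3α-(tert-butyldimethylsilyloxy)-8-(triethylsilyloxy)-5,6-seco-eremophila-5(10),6,8-triene without the C7 side chain | CC(C)(C)[Si](C)(C)O[C@@H]1CCC(/C=C(O[Si](CC)(CC)CC)\C=C)=C(C)[C@H]1C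
A2 | alternative 1 | 3α-(tert-butyldimethylsilyloxy)-8-(triethylsilyloxy)eremophila-7,9-diene without the C7 side chain | CC(C)(C)[Si](C)(C)O[C@@H]1CCC2=CC(O[Si](CC)(CC)CC)=CC[C@]2(C)[C@H]1C
A3 | alternative 2 | (2E,6E)-farnesyl diphosphate | CC(C)=CCC/C(C)=C/CC/C(C)=C/COP(=O)(O)OP(=O)(O)O
A4 | alternative 2 | (+)-aristolochene, (4S,5R,7S)-eremophila-9,11-diene | C1CCC2=CC[C@H](C(C)=C)C[C@]2(C)[C@H]1C
A5 | alternative 3 | 2,3-dimethylcyclodec-2-ene-1,7-dione | O=C1CCCC(=O)CCCC(C)=C1C
A6 | alternative 3 | trans-fused 4β,5β-dimethyldecalin-3,9-dione (eremophilane numbering) | O=C1CC[C@H]2C(=O)CCC[C@]2(C)[C@H]1C
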